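**The reading.** The reading was wanted at 4.0 min, but elm, the very flask in question, had been followed to 3.00 min, so I carried it across the gap by hand.

| flask | starting material | reagent | second substrate | third substrate | temperature | remark | time |
|---|---|---|---|---|---|---|---|
| elm | 0.050 M | 1.2 equiv | 5 equiv | 0.50 equiv | 20 °C | the very flask that is asked about, followed so far |  |
| oak | 0.034 M | 1.2 equiv | 5 equiv | 0.50 equiv | 15 °C | run made earlier |  |
| flask | 0.050 M | 1.20 equiv | 5.00 equiv | 0.500 equiv | 20 °C |  | 4.0 min |

- elm (time / min: target / %): 0.417: 18.4; 1.00: 23.7; 2.00: 22.8; 3.00: 19.4
- oak (time / s: target / %): 10.0: 6.4; 15.0: 8.1; 40.0: 17.0; 80.0: 24.2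

(standard deviation of a reading: 0.5 percentage points)

- removed target is counted in
- additions bring no volume worth counting

- west: at 4.0 min take out 90% of the target then present, then wait 2.0 min
- south-east: at 4.0 min add reagent, 100% of the amount charged, then wait 2.0 min
- east: at 4.0 min raise the temperature by 20 K, then wait 2.0 min
- north-west: change nothing and wait 2.0 min more

1. target, in percent of the starting material first charged, at 4.0 min
2. what to do for the largest gain in target; "none" if nothing gains more than 2 percentage points (west / south-east / east / north-west / none)
3. target present, with what was taken out counted in, in percent of the starting material first charged, after south-east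
4. target present, with what was taken out counted in, in percent of the starting material first charged, after east

**Fast rung.** The rise came first. Elm held 18.4% target at 0.417 min, already 77.6% of the 23.7% read at 1.00 min. Oak, colder and more dilute, needed 80.0 s to reach 24.2%.

**Middle rung.** Next came the turn. Elm's readings at 1.00 min and 2.00 min differed by 0.9 percentage points, against 0.71 points of scatter on such a difference, so I read a flat top there, where target was made about as fast as it was lost.

**Slow rung.** Past the top, elm showed net loss. I took its fractional fall between the last two readings, 0.161 min⁻¹, as a pseudo-first-order constant. From it I defined the loss half-life, the time in which target halves at that fractional rate 4.29 min.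

**My reckoning.** The missing 1.00 min was 0.233 of a half-life, so I committed to 16.5%. Carrying the scatter of the two readings forward gave that figure an uncertainty of about 1.1 points. Waiting 2.0 min more was 0.466 of a half-life, a cost of 4.6 points. A remedy had to outrun that, but the readings did not show what was left to react, so the half-life stopped short of choosing.

**The forecast.** The forecast gave 16.3%, chose south-east, and put south-east at 29% and east at 5%. Its figure for 4.0 min stood 0.20 points lower than mine. Its ground for the choice: “fresh reagent converts about 22 % more starting material”.

**The result.** The flask gave 17.5%, and south-east was best, reaching 23.1%, a gain of 5.6 points; east gave 10.2%. At 4.00 min it held 70.0% side product and 12.5% starting material.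

    second substrate ⇌ dormant form (K = 5.30, k = 0.209 s⁻¹, Ea = 68.0 kJ mol⁻¹, ΔH = −22.0 kJ mol⁻¹)
    second substrate + reagent → second product (k = 0.0526 M⁻¹ s⁻¹, Ea = 66.0 kJ mol⁻¹)
    third substrate + reagent → third product (k = 0.276 M⁻¹ s⁻¹, Ea = 64.0 kJ mol⁻¹)
    starting material + reagent → target (k = 0.246 M⁻¹ s⁻¹, Ea = 48.0 kJ mol⁻¹)
    starting material + target → side product (k = 0.434 M⁻¹ s⁻¹, Ea = 54.0 kJ mol⁻¹)
    (constants at 20 °C)

**Half-life again.** From 17.5%, the half-life predicted a drop of 4.8 points over 2.0 min, while the flask dropped 2.8 points. For a neighbour flask, the same recipe at 0.20 M, I divided the half-life by the concentration ratio, which gave 1.07 min. Elm's last reading, placed at 0.750 min on that scaled clock and carried to 4.0 min, gave my 2.38%; the neighbour held 6.13%.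

The data are calculated for an exercise; the scatter is artificial.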